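In a closed flask the substrate charged stays on the books: target, substrate and whatever the readings do not show add up to 100 percent at each moment. You have one run of this very flask, followed to 20.0 h, and a neighbour flask with the same charge and temperature, read at 5.0 d. The two differ in waiting time.

- teal: substrate 0.62 M; partner 2.48 M; temperature 5 °C; the very flask that is asked about, followed so far
- flask: substrate 0.62 M; partner 2.48 M; temperature 5 °C; time 30 h

teal run (percent of the substrate charged)

| time / h | target / % | substrate / % |
|---|---|---|
| 1.33 | 27.6 | 52.2 |
| 2.50 | 38.3 | 31.2 |
| 5.00 | 48.3 | 13.4 |
| 10.0 | 53.8 | 3.3 |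
| 20.0 | 55.5 | 1.5 |

(readings scatter by 0.5 percentage points)

- target that was removed still counts
- the earlier runs do not show what temperature does; that part of a forecast is a guess

- delta: at 30 h raise the temperature by 20 K, then wait 15 h
- eta: change nothing and wait 15 h more
- theta: at 30 h take out 90% of the target then present, then wait 15 h

- target, in percent of the substrate first charged, at 30 h
- the option that brings most further target ("none" if no option brings more than 2 percentage points) (delta / eta / theta / none)
- target present, with what was taken out counted in, in percent of the substrate first charged, after delta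
- target present, with what was taken out counted in, in percent of the substrate first charged, after theta

At the first reading, target over substrate lost is 0.577. Call this reading the yield ratio, the target paid per unit of substrate lost, a selectivity. Now watch the tail. Substrate's half-life reads 2.47 h up to 10.0 h, then 8.79 h up to 20.0 h, which is longer. Over that tail target gains 1.7 percentage points, but the substrate lost buys 1 point at the yield ratio, so target gains more than it should. With a scatter of 0.5 points that is a hint, not a proof. Still, two time constants are what a second compartment looks like, so I suspect an unseen store feeding substrate back.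

My own reckoning keeps the tail's pace and puts target at 57.2% at 30 h. The neighbour flask should then stand above this one by the yield ratio times what the store gives up in the extra 90.0 h. The substrate visible at 20.0 h is worth 0.87 points.

The forecast says 55.8%, between 55% and 56.6%, which is below my figure. It expects 56.2% after delta and 56.3% after theta, and its best option is none, since “only about 1.5% of substrate is left, worth under 1 point of target”.

The flask gives 57.8%. Delta is best, adding 6.1 points, more than eta's 1.5 points or theta's 1.5 points, and it ends at 63.9%, while theta ends at 59.3%.

    intermediate A → side product A (k = 0.00560 min⁻¹, Ea = 90.0 kJ mol⁻¹)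
    substrate + partner → intermediate A (k = 0.00100 M⁻¹ min⁻¹, Ea = 69.0 kJ mol⁻¹)
    partner + intermediate C → side product B (k = 3.80 × 10⁻⁴ M⁻¹ min⁻¹, Ea = 58.0 kJ mol⁻¹)
    substrate + partner → intermediate B (k = 6.80 × 10⁻⁵ M⁻¹ min⁻¹, Ea = 68.0 kJ mol⁻¹)
    intermediate B ⇌ intermediate C (K = 37.0, k = 0.00290 min⁻¹, Ea = 87.0 kJ mol⁻¹, ΔH = −33.0 kJ mol⁻¹)
    substrate + partner → target (k = 0.00200 M⁻¹ min⁻¹, Ea = 58.0 kJ mol⁻¹)
    2 partner → homo dimer (k = 1.90 × 10⁻⁴ M⁻¹ min⁻¹, Ea = 67.0 kJ mol⁻¹)
    substrate ⇌ dormant form (K = 2.80, k = 0.00130 min⁻¹, Ea = 87.0 kJ mol⁻¹, ΔH = −31.0 kJ mol⁻¹)
    partner → decomposition product (k = 2.10 × 10⁻⁶ min⁻¹, Ea = 107 kJ mol⁻¹)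
    (constants at 5 °C)

The store is the dormant form, 10.1% of the charge at 30.0 h, beside 1.29% of free substrate. Part of the answer to delta's gain is this store: with the step from substrate to dormant form struck out, both ways, delta brings 0.079 points, where this flask has 6.1 points. At the yield ratio those two amounts are worth 6.6 points. In the neighbour flask they have shrunk by 7.6 points, worth 4.4 points, and its target stands 5 points above this flask's.

The earlier runs and the new flask were generated by integration from invented constants; noise was put on by code.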